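Atoms are numbered as in labdanes (ring A: C1–C5 and C10; ring B: C5–C10; side chain C11–C16; methyl groups C17–C20).
Cuts: the butenolide is removed at C12–C13 (alkylation of a thio-lactone), the 6β-acetate is traced back to a C5=C6 alkene, and ring B is then cut at C6–C7 and C9–C10 into 1,1,3-trimethyl-2-methylidenecyclohexane (ring A, C6, C18–C20) and 1-chloro-4-methylpent-4-en-3-one (C7–C9, C11, C12, C17).
Enabling feature: C6–C7 and C9–C10 face each other across ring B, C9 is a carbinol carbon and C4 is quaternary. An exocyclic C5=C6 methylene on ring A therefore has only one allylic hydrogen (C10–H) and can act twice as ene donor: through C6 toward C7 of the enone, then through C10 toward the C9 carbonyl. The final proton loss leaves C5=C6 as the handle for the C6 oxygen.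
Forward order: ring A is bought; ring B is closed in one flask (C6–C7, then C9–C10); C6 is oxygenated (hydroboration, oxidation, reduction); the lactone is attached and its double bond is formed last.
Stereochemistry: C8 from a chiral Lewis acid in the ene step; C9 and C10 relayed from C8 in the chair closure; C5 and C6 from α-face hydroboration; C6 then inverted by oxidation and α-face hydride reduction.

Key step: step 3

Remark: the sense of face selection of the oxazaborolidinium catalyst with this α-methyl enone is to be established on the first run.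

Step 1
Reactants: 1 2,2,6-trimethylcyclohexan-1-one (racemic)
Product: 2 1,1,3-trimethyl-2-methylidenecyclohexane (racemic)
Conditions: Ph3PCH3Br, KOC(CH3)3, toluene, 110 °C
Reagents that add atoms: methyltriphenylphosphonium bromide, C[P+](c1ccccc1)(c1ccccc1)c1ccccc1.[Br-]
Why: Wittig methylenation with the non-stabilised ylide in hot toluene is the standard answer to hindered ketones, and the stereocentre of 1 needs no control because it is erased in step 3.

Step 2
Reactants: 3 3-chloropropanoyl chloride; 4 tributyl(prop-1-en-2-yl)stannane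
Product: 5 1-chloro-4-methylpent-4-en-3-one
Conditions: PdCl2(PPh3)2 (2 mol %), THF, 50 °C
Reagents that add atoms: none
Why: Stille acylation of an acid chloride with an alkenylstannane should give the α-methyl enone without touching the alkyl chloride; no stereocentre is formed.

Step 3
Reactants: 2 1,1,3-trimethyl-2-methylidenecyclohexane (2 equiv); 5 1-chloro-4-methylpent-4-en-3-one
Product: 7 (1R,2R,8aS)-1-(2-chloroethyl)-2,5,5,8a-tetramethyl-1,2,3,5,6,7,8,8a-octahydronaphthalen-1-ol, via ketone 6 (not isolated)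
Conditions: oxazaborolidinium triflimide from 3,3-diphenyl-1-(2-methylphenyl)tetrahydro-1H,3H-pyrrolo[1,2-c][1,3,2]oxazaborole and HN(SO2CF3)2 (20 mol %, the catalyst enantiomer that delivers the (R)-ketone 6), CH2Cl2, −78 → −20 °C; then Me2AlCl (2 equiv), −78 → 0 °C
Reagents that add atoms: none
Why: Proposed new method: the boron Lewis acid binds the carbonyl of 5, the exocyclic CH2 of 2 (C6) adds to the enone β-carbon (C7) in a concerted, suprafacial ene reaction that moves the only allylic hydrogen of 2 (C10–H, C4 being quaternary) to C8 and leaves the double bond at C5=C10 (ketone 6), after which Me2AlCl activates the C9 ketone, C10 of the tetrasubstituted alkene attacks it (Prins-type cation–olefin closure) and the C5 cation loses a C6 proton to an aluminium-bound methyl group to give the C5=C6 alkene. The closest known reaction types are the dialkylaluminium chloride-promoted two-fold ene annulation of methylenecycloalkanes with vinyl ketones and enals and, for the face control, oxazaborolidinium-catalysed Diels–Alder reactions of α-substituted enals and enones. Ring B closes in a 6-endo-trig mode through a chair transition state. C8 is set by the catalyst, which shields one face of the bound enone; C10 is set by C8, because only the chair with the C8 methyl equatorial avoids a 1,3-diaxial contact with the C10 methyl; C9 is set in the same chair, the aluminium-bound oxygen taking the axial site anti to the C10 methyl and next to the developing C5 cation, so that the chloroethyl chain is equatorial. The step needs closure at C10 and not at C5 (six-membered ring against a crowded spiro five-membered ring), proton loss toward C6 (C4 carries no hydrogen) and configurational stability of the α-methyl ketone between the two stages, which the low temperature and the non-basic Lewis acids should secure.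

Step 4
Reactants: 7 (1R,2R,8aS)-1-(2-chloroethyl)-2,5,5,8a-tetramethyl-1,2,3,5,6,7,8,8a-octahydronaphthalen-1-ol
Product: 9 (1R,2R,4S,4aS,8aS)-1-(2-chloroethyl)-2,5,5,8a-tetramethyldecahydronaphthalene-1,4-diol, via alkylborane 8 (not isolated)
Conditions: BH3·THF (4 equiv), THF, 0 → 45 °C; then NaOH, H2O2, H2O, 0 °C
Reagents that add atoms: hydrogen peroxide, OO
Why: Hydroboration–oxidation adds syn and anti-Markovnikov to C5=C6 from the α face, which is free of the axial C10 and C4 methyl groups and carries the borane-binding 9α-oxygen, so that 5α-H (trans ring fusion) and 6α-OH should result.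

Step 5
Reactants: 9 (1R,2R,4S,4aS,8aS)-1-(2-chloroethyl)-2,5,5,8a-tetramethyldecahydronaphthalene-1,4-diol
Product: 10 (3R,4R,4aS,8aS)-4-(2-chloroethyl)-4-hydroxy-3,4a,8,8-tetramethyloctahydronaphthalen-1(2H)-one
Conditions: (n-Pr4N)RuO4 (5 mol %), N-methylmorpholine N-oxide, 4 Å molecular sieves, CH2Cl2, 25 °C
Reagents that add atoms: none
Why: Ley–Griffith oxidation converts the secondary C6 alcohol to the ketone while the tertiary C9 alcohol cannot react, and the neutral conditions leave C5 as set.

Step 6
Reactants: 10 (3R,4R,4aS,8aS)-4-(2-chloroethyl)-4-hydroxy-3,4a,8,8-tetramethyloctahydronaphthalen-1(2H)-one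
Product: 11 (1R,2R,4R,4aS,8aS)-1-(2-chloroethyl)-2,5,5,8a-tetramethyldecahydronaphthalene-1,4-diol
Conditions: NaBH4, CH3OH, 0 °C
Reagents that add atoms: none
Why: Substrate-controlled hydride reduction: the β face of the C6 ketone is blocked by the 1,3-diaxial C10 and C4 methyl groups, so hydride should enter from the α face and give the axial 6β-alcohol.

Step 7
Reactants: 12 3-bromodihydrofuran-2(3H)-one (racemic); 13 benzenethiol
Product: 14 3-(phenylsulfanyl)dihydrofuran-2(3H)-one (racemic)
Conditions: Et3N, CH2Cl2, 0 → 25 °C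
Reagents that add atoms: none
Why: SN2 displacement of the α-bromo lactone by thiolate; the stereocentre is of no consequence because it becomes sp2 in step 10.

Step 8
Reactants: 11 (1R,2R,4R,4aS,8aS)-1-(2-chloroethyl)-2,5,5,8a-tetramethyldecahydronaphthalene-1,4-diol; 14 3-(phenylsulfanyl)dihydrofuran-2(3H)-one
Product: 17 3-{2-[(1R,2R,4R,4aS,8aS)-1,4-dihydroxy-2,5,5,8a-tetramethyldecahydronaphthalen-1-yl]ethyl}-3-(phenylsulfanyl)dihydrofuran-2(3H)-one (both epimers at the sulfur-bearing carbon), via iodide 15 (not isolated), via lithium enolate 16 (not isolated)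
Conditions: 11, NaI, acetone, 56 °C, then evaporation; 14, LiN(SiMe3)2, THF, −78 °C; iodide added in THF–DMPU, −78 → 25 °C
Reagents that add atoms: none
Why: Finkelstein exchange followed by SN2 alkylation of the sulfur-stabilised lactone enolate at the primary C12 iodide forms C12–C13; the enolate is too weak a base to deprotonate the two hydroxyl groups, and both epimers of the new quaternary carbon converge in step 10.

Step 9
Reactants: 17 3-{2-[(1R,2R,4R,4aS,8aS)-1,4-dihydroxy-2,5,5,8a-tetramethyldecahydronaphthalen-1-yl]ethyl}-3-(phenylsulfanyl)dihydrofuran-2(3H)-one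
Product: 18 (1R,3R,4R,4aS,8aS)-4-hydroxy-3,4a,8,8-tetramethyl-4-{2-[2-oxo-3-(phenylsulfanyl)tetrahydrofuran-3-yl]ethyl}decahydronaphthalen-1-yl acetate
Conditions: Ac2O, DMAP, pyridine, 50 °C
Reagents that add atoms: acetic anhydride, CC(=O)OC(C)=O
Why: DMAP-catalysed acylation should acetylate only the secondary 6β-hydroxyl, since the tertiary 9α-hydroxyl is flanked by two fully substituted carbons, and the lactone has no acidic α-hydrogen at this stage.

Step 10
Reactants: 18 (1R,3R,4R,4aS,8aS)-4-hydroxy-3,4a,8,8-tetramethyl-4-{2-[2-oxo-3-(phenylsulfanyl)tetrahydrofuran-3-yl]ethyl}decahydronaphthalen-1-yl acetate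
Product: 20 (1R,3R,4R,4aS,8aS)-4-hydroxy-3,4a,8,8-tetramethyl-4-[2-(2-oxo-2,5-dihydrofuran-3-yl)ethyl]decahydronaphthalen-1-yl acetate, via sulfoxide 19 (not isolated)
Conditions: mCPBA (1.0 equiv), CH2Cl2, −78 → 0 °C; then toluene, 110 °C
Reagents that add atoms: none
Why: Sulfide oxidation and thermal syn-elimination of the sulfoxide, which in α-alkyl-α-sulfinyl γ-lactones places the double bond in the ring, should give the butenolide without affecting any stereocentre.

Compound list
1 | 2,2,6-trimethylcyclohexan-1-one (racemic) | CC1CCCC(C)(C)C1=O | starting material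
2 | 1,1,3-trimethyl-2-methylidenecyclohexane (racemic) | C=C1C(C)CCCC1(C)C | intermediate
3 | 3-chloropropanoyl chloride | O=C(Cl)CCCl | starting material
4 | tributyl(prop-1-en-2-yl)stannane | C=C(C)[Sn](CCCC)(CCCC)CCCC | starting material
5 | 1-chloro-4-methylpent-4-en-3-one | C=C(C)C(=O)CCCl | intermediate
6 | (4R)-1-chloro-4-methyl-6-(2,6,6-trimethylcyclohex-1-en-1-yl)hexan-3-one | ClCCC(=O)[C@H](C)CCC1=C(C)CCCC1(C)C | intermediate
7 | (1R,2R,8aS)-1-(2-chloroethyl)-2,5,5,8a-tetramethyl-1,2,3,5,6,7,8,8a-octahydronaphthalen-1-ol | C1[C@@H](C)[C@](O)(CCCl)[C@@]2(C)CCCC(C)(C)C2=C1 | intermediate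
8 | [(1S,3R,4R,4aS,8aS)-4-(2-chloroethyl)-4-hydroxy-3,4a,8,8-tetramethyldecahydronaphthalen-1-yl]borane (BH2 at C6α, H at C5α) | B[C@H]1C[C@@H](C)[C@](O)(CCCl)[C@@]2(C)CCCC(C)(C)[C@H]12 | intermediate
9 | (1R,2R,4S,4aS,8aS)-1-(2-chloroethyl)-2,5,5,8a-tetramethyldecahydronaphthalene-1,4-diol (6α,9α-diol) | O[C@H]1C[C@@H](C)[C@](O)(CCCl)[C@@]2(C)CCCC(C)(C)[C@H]12 | intermediate
10 | (3R,4R,4aS,8aS)-4-(2-chloroethyl)-4-hydroxy-3,4a,8,8-tetramethyloctahydronaphthalen-1(2H)-one | O=C1C[C@@H](C)[C@](O)(CCCl)[C@@]2(C)CCCC(C)(C)[C@H]12 | intermediate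
11 | (1R,2R,4R,4aS,8aS)-1-(2-chloroethyl)-2,5,5,8a-tetramethyldecahydronaphthalene-1,4-diol (6β,9α-diol) | O[C@@H]1C[C@@H](C)[C@](O)(CCCl)[C@@]2(C)CCCC(C)(C)[C@H]12 | intermediate
12 | 3-bromodihydrofuran-2(3H)-one (racemic) | O=C1OCCC1Br | starting material
13 | benzenethiol | Sc1ccccc1 | starting material
14 | 3-(phenylsulfanyl)dihydrofuran-2(3H)-one (racemic) | O=C1OCCC1Sc1ccccc1 | intermediate
15 | (1R,2R,4R,4aS,8aS)-1-(2-iodoethyl)-2,5,5,8a-tetramethyldecahydronaphthalene-1,4-diol | O[C@@H]1C[C@@H](C)[C@](O)(CCI)[C@@]2(C)CCCC(C)(C)[C@H]12 | intermediate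
16 | lithium 3-(phenylsulfanyl)-4,5-dihydrofuran-2-olate | [Li+].[O-]C1=C(Sc2ccccc2)CCO1 | intermediate
17 | 3-{2-[(1R,2R,4R,4aS,8aS)-1,4-dihydroxy-2,5,5,8a-tetramethyldecahydronaphthalen-1-yl]ethyl}-3-(phenylsulfanyl)dihydrofuran-2(3H)-one (both epimers at the sulfur-bearing carbon) | O[C@@H]1C[C@@H](C)[C@](O)(CCC3(Sc4ccccc4)CCOC3=O)[C@@]2(C)CCCC(C)(C)[C@H]12 | intermediate
18 | (1R,3R,4R,4aS,8aS)-4-hydroxy-3,4a,8,8-tetramethyl-4-{2-[2-oxo-3-(phenylsulfanyl)tetrahydrofuran-3-yl]ethyl}decahydronaphthalen-1-yl acetate | CC(=O)O[C@@H]1C[C@@H](C)[C@](O)(CCC3(Sc4ccccc4)CCOC3=O)[C@@]2(C)CCCC(C)(C)[C@H]12 | intermediate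
19 | (1R,3R,4R,4aS,8aS)-4-hydroxy-3,4a,8,8-tetramethyl-4-{2-[2-oxo-3-(phenylsulfinyl)tetrahydrofuran-3-yl]ethyl}decahydronaphthalen-1-yl acetate | CC(=O)O[C@@H]1C[C@@H](C)[C@](O)(CCC3(S(=O)c4ccccc4)CCOC3=O)[C@@]2(C)CCCC(C)(C)[C@H]12 | intermediate
20 | (1R,3R,4R,4aS,8aS)-4-hydroxy-3,4a,8,8-tetramethyl-4-[2-(2-oxo-2,5-dihydrofuran-3-yl)ethyl]decahydronaphthalen-1-yl acetate; (5S,6R,8R,9R,10S)-6-acetoxy-9-hydroxylabd-13-en-16,15-olide | CC(=O)O[C@@H]1C[C@@H](C)[C@](O)(CCC2=CCOC2=O)[C@@]2(C)CCCC(C)(C)[C@H]12 | target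

Total step count: 10. Longest linear sequence: 8 steps (steps 1, 3, 4, 5, 6, 8, 9, 10).

Steps most likely to fail

Step 3 (bears the label). The ene step may run without face control at the bound enone, or the α-methyl ketone may lose its configuration before ring closure, so that the bicyclic alcohol forms in low enantiomeric purity. The fallback uses known chemistry only and sets out from 2 and 5. The annulation is run with the achiral Lewis acid Me2AlCl alone (CH2Cl2, 0 → 25 °C), the direct counterpart of the established two-fold ene annulation of methylenecycloalkanes with vinyl ketones. It passes through racemic ketone, that is 6 together with its enantiomer (4S)-1-chloro-4-methyl-6-(2,6,6-trimethylcyclohex-1-en-1-yl)hexan-3-one F1. It gives the racemic alcohol, that is 7 together with its enantiomer (1S,2S,8aR)-1-(2-chloroethyl)-2,5,5,8a-tetramethyl-1,2,3,5,6,7,8,8a-octahydronaphthalen-1-ol F2. The enantiomers are separated by preparative chromatography on a chiral stationary phase (cellulose tris(3,5-dimethylphenylcarbamate)), and the route is rejoined at 7.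

Step 4. Borane addition to the trisubstituted C5=C6 bond, flanked by two quaternary carbons, may be slow or may lose its face selectivity. The fallback sets out from 7. Epoxidation with mCPBA (NaHCO3, CH2Cl2, 0 °C) on the open α face should give the 5α,6α-epoxide of 7 F3. BF3·OEt2 in CH2Cl2 at −78 °C should then induce a Meinwald rearrangement, with hydride shift from C6 to C5, to the cis-fused ketone (3R,4R,4aS,8aR)-4-(2-chloroethyl)-4-hydroxy-3,4a,8,8-tetramethyloctahydronaphthalen-1(2H)-one F4. Equilibration at C5 with NaOCH3 in methanol leads to the trans-fused ketone, and the route is rejoined at 10.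

Step 8. The lactone enolate may act as a base on the γ-hydroxy iodide (elimination, or closure of the tertiary alkoxide to an oxetane) instead of substituting at C12. The fallback replaces the alkylation by an olefination and sets out from 11 through iodide 15. Kornblum-type oxidation with trimethylamine N-oxide in DMSO at 25 °C should give 2-[(1R,2R,4R,4aS,8aS)-1,4-dihydroxy-2,5,5,8a-tetramethyldecahydronaphthalen-1-yl]acetaldehyde F5. Wittig reaction with commercial 3-(triphenyl-λ5-phosphanylidene)dihydrofuran-2(3H)-one in toluene at 80 °C should give (3E)-3-{2-[(1R,2R,4R,4aS,8aS)-1,4-dihydroxy-2,5,5,8a-tetramethyldecahydronaphthalen-1-yl]ethylidene}dihydrofuran-2(3H)-one F6. Acetylation (Ac2O, DMAP, pyridine) gives (1R,3R,4R,4aS,8aS)-4-hydroxy-3,4a,8,8-tetramethyl-4-{(2E)-2-[2-oxodihydrofuran-3(2H)-ylidene]ethyl}decahydronaphthalen-1-yl acetate F7. RhCl3·3H2O in ethanol at 80 °C then moves the exocyclic double bond into the lactone ring, and the route is rejoined at 20.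

Further compounds
F1 | step 3 | (4S)-1-chloro-4-methyl-6-(2,6,6-trimethylcyclohex-1-en-1-yl)hexan-3-one | ClCCC(=O)[C@@H](C)CCC1=C(C)CCCC1(C)C
F2 | step 3 | (1S,2S,8aR)-1-(2-chloroethyl)-2,5,5,8a-tetramethyl-1,2,3,5,6,7,8,8a-octahydronaphthalen-1-ol | C1[C@H](C)[C@@](O)(CCCl)[C@]2(C)CCCC(C)(C)C2=C1
F3 | step 4 | 5α,6α-epoxide of 7 (labdane numbering; oxygen on the face of the 9-hydroxyl) | O1[C@H]2C[C@@H](C)[C@](O)(CCCl)[C@@]3(C)CCCC(C)(C)[C@]123
F4 | step 4 | (3R,4R,4aS,8aR)-4-(2-chloroethyl)-4-hydroxy-3,4a,8,8-tetramethyloctahydronaphthalen-1(2H)-one (cis-fused, 5β-H) | O=C1C[C@@H](C)[C@](O)(CCCl)[C@@]2(C)CCCC(C)(C)[C@@H]12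
F5 | step 8 | 2-[(1R,2R,4R,4aS,8aS)-1,4-dihydroxy-2,5,5,8a-tetramethyldecahydronaphthalen-1-yl]acetaldehyde | O[C@@H]1C[C@@H](C)[C@](O)(CC=O)[C@@]2(C)CCCC(C)(C)[C@H]12
F6 | step 8 | (3E)-3-{2-[(1R,2R,4R,4aS,8aS)-1,4-dihydroxy-2,5,5,8a-tetramethyldecahydronaphthalen-1-yl]ethylidene}dihydrofuran-2(3H)-one | O[C@@H]1C[C@@H](C)[C@](O)(C/C=C3\CCOC3=O)[C@@]2(C)CCCC(C)(C)[C@H]12
F7 | step 8 | (1R,3R,4R,4aS,8aS)-4-hydroxy-3,4a,8,8-tetramethyl-4-{(2E)-2-[2-oxodihydrofuran-3(2H)-ylidene]ethyl}decahydronaphthalen-1-yl acetate | CC(=O)O[C@@H]1C[C@@H](C)[C@](O)(C/C=C3\CCOC3=O)[C@@]2(C)CCCC(C)(C)[C@H]12
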